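**Retrosynthetic overview**

- The target comes from deallylation of its 5,7-bis(allyl) ether, whose C4 carbinol is set by catalyst-controlled reduction of the chroman-4-one; that diketone is traced back through protecting-group exchange and double oxidation to a racemic diol.
- Key disconnection of the diol: C3–C4 and O1–C8a of pyran ring B and, in the same flask, the C8–side-chain bond. This leads to 6-chloro-2,4-dimethoxy-3-methylbenzaldehyde, the three-atom unit LiCH2C(CH3)2OLi and 3-phenylpropanal.
- Enabling feature: in the fully substituted benzene ring A, the ether carbon C8a sits between C4a (bearing C4) and C8 (bearing the acyl group). An aryne across C8–C8a can therefore be captured at C8a by an alkoxide tethered through C4–C3–C2 (closing ring B), leaving its carbanion at C8, exactly where the side chain is needed.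
- Ring order: ring A is bought and chlorinated at the future C8a; ring B closes in the key step; the C4 stereocentre is set afterwards by asymmetric transfer hydrogenation.

Key step: step 2

Remark: chroman numbering (O1, C2, C3, C4, C4a, C5 to C8, C8a) is used for all bicyclic compounds; the target carbinol is (4R); all starting materials are assumed to be commercially available.

**Route**

Step 1
Reactants: 1 2,4-dimethoxy-3-methylbenzaldehyde
Product: 5 6-chloro-2,4-dimethoxy-3-methylbenzaldehyde, via lithium α-amino alkoxide 2 (not isolated), via ortho-lithiated α-amino alkoxide 3 (not isolated), via ortho-chlorinated α-amino alkoxide 4 (not isolated)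
Conditions: LiN(CH3)CH2CH2N(CH3)2 (from the diamine and n-BuLi, 1.1 equiv), THF, −20 °C; n-BuLi (3 equiv), −20 °C; C2Cl6, −78 °C → rt; H2O
Reagents that add atoms: hexachloroethane, ClC(Cl)(Cl)C(Cl)(Cl)Cl
Why: In situ protection of the aldehyde as a lithium α-amino alkoxide, whose chelating dimethylaminoethyl arm should deliver n-BuLi to the only hydrogen ortho to the masked formyl group (directed ortho-metalation; the position between the methoxy groups is blocked by methyl), followed by Cl+ transfer from C2Cl6 and hydrolytic release of the aldehyde on work-up.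

Step 2
Reactants: 5 6-chloro-2,4-dimethoxy-3-methylbenzaldehyde; 6 1-chloro-2-methylpropan-2-ol; 7 3-phenylpropanal
Product: 13 1-(4-hydroxy-5,7-dimethoxy-2,2,6-trimethylchroman-8-yl)-3-phenylpropan-1-ol, via β-oxido alkyllithium 8 (not isolated), via dilithium dialkoxide 9 (not isolated), via ring-lithiated chloroarene 10 (not isolated), via aryne 11 (not isolated), via C8-lithiated chroman alkoxide 12 (not isolated)
Conditions: 6, n-BuLi (1 equiv) then LiC10H8 (2 equiv), THF, −78 °C; 5, −78 °C; s-BuLi/TMEDA (1.2 equiv), −78 → 0 °C (high dilution); 7, −78 °C → rt; H2O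
Reagents that add atoms: none
Why: Proposed new method: an anionic aryne relay in which the β-oxido alkyllithium 8 adds to the aldehyde of 5 (C3–C4 bond, giving 9), s-BuLi removes the only ring hydrogen (flanked by Cl and OMe, giving 10), warming expels LiCl to give aryne 11, the tethered tertiary lithium alkoxide adds to the aryne at C8a (O1–C8a bond) and the resulting C8 aryllithium 12 adds to aldehyde 7. Each event has close precedent on simpler substrates (1,2-addition of β-oxido organolithiums to aldehydes, 3-methoxybenzyne generation from 2-chloro-6-methoxyphenyllithium, ring closure of alkoxides onto tethered arynes, electrophilic trapping of the aryllithium left by nucleophile–aryne addition), but their combination into one relay on one substrate is new. Ring B closes in a 6-exo-dig mode by attack of O1 on the aryne carbon next to C4a. The two carbinol stereocentres (C4 and the side-chain CHOH) form without control, which is accepted because both are oxidised in step 3 and C4 is reset in step 6. The step needs regioselective aryne capture, and this is secured twice over: the C4–C3–C2 tether can reach only C8a (the C4 alkoxide would have to close a four-membered ring), and the inductive effect of the neighbouring 7-methoxy group directs the nucleophile to the distal aryne carbon and stabilises the carbanion at C8.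

Step 3
Reactants: 13 1-(4-hydroxy-5,7-dimethoxy-2,2,6-trimethylchroman-8-yl)-3-phenylpropan-1-ol
Product: 14 5,7-dimethoxy-2,2,6-trimethyl-8-(3-phenylpropanoyl)chroman-4-one
Conditions: Dess–Martin periodinane (3 equiv), pyridine, CH2Cl2, 0 °C → rt
Reagents that add atoms: none
Why: Dess–Martin oxidation should convert both secondary benzylic carbinols into ketones under buffered, non-acidic conditions, which erases the two uncontrolled stereocentres and leaves the aryl and ring ethers untouched.

Step 4
Reactants: 14 5,7-dimethoxy-2,2,6-trimethyl-8-(3-phenylpropanoyl)chroman-4-one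
Product: 15 5,7-dihydroxy-2,2,6-trimethyl-8-(3-phenylpropanoyl)chroman-4-one
Conditions: BCl3 (5 equiv), CH2Cl2, −78 → 0 °C; H2O
Reagents that add atoms: none
Why: Chelation-assisted Lewis-acid ether cleavage, in which BCl3 bridges each carbonyl oxygen and its neighbouring methoxy oxygen in a six-membered chelate so that chloride removes exactly these two methyl groups, while the weakly basic vinylogous-ester oxygen O1 should stay intact; it is done at the diketone stage because the later C4 carbinol would not survive a Lewis acid.

Step 5
Reactants: 15 5,7-dihydroxy-2,2,6-trimethyl-8-(3-phenylpropanoyl)chroman-4-one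
Product: 16 5,7-bis(allyloxy)-2,2,6-trimethyl-8-(3-phenylpropanoyl)chroman-4-one
Conditions: allyl bromide (3 equiv), K2CO3, DMF, 50 °C
Reagents that add atoms: allyl bromide, C=CCBr
Why: Williamson O-alkylation of the two chelated phenols with a small electrophile, installing groups that can later be removed under neutral conditions and that twist the side-chain ketone out of the ring plane for the next step.

Step 6
Reactants: 16 5,7-bis(allyloxy)-2,2,6-trimethyl-8-(3-phenylpropanoyl)chroman-4-one
Product: 17 1-[(4R)-5,7-bis(allyloxy)-4-hydroxy-2,2,6-trimethylchroman-8-yl]-3-phenylpropan-1-one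
Conditions: RuCl[(R,R)-TsDPEN](p-cymene) (3 mol%), HCO2Na (5 equiv), H2O/DMF, 40 °C
Reagents that add atoms: none
Why: Noyori-type asymmetric transfer hydrogenation, in which the (R,R)-TsDPEN ruthenium hydride delivers H−/H+ through the outer-sphere six-membered transition state organised by the CH–π contact between the cymene ligand and the fused arene, so the catalyst sets C4 as (R) as it does for 4-chromanone and 1-tetralone; the side-chain ketone, flanked by two ortho oxygen substituents and twisted out of conjugation, should not react, and the neutral formate medium spares the allyl ethers and the acid-labile benzylic alcohol.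

Step 7
Reactants: 17 1-[(4R)-5,7-bis(allyloxy)-4-hydroxy-2,2,6-trimethylchroman-8-yl]-3-phenylpropan-1-one
Product: 18 1-[(4R)-4,5,7-trihydroxy-2,2,6-trimethylchroman-8-yl]-3-phenylpropan-1-one
Conditions: Pd(PPh3)4 (5 mol%), morpholine (10 equiv), THF, rt
Reagents that add atoms: none
Why: Tsuji–Trost-type deallylation, in which zerovalent palladium ionises the aryl allyl ethers to π-allyl complexes that are intercepted by excess morpholine, a neutral process that should not ionise or epimerise the C4 benzylic alcohol.

**Compound list**

1 | 2,4-dimethoxy-3-methylbenzaldehyde | O=Cc1ccc(OC)c(C)c1OC | starting material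
2 | lithium α-amino alkoxide of 1 (adduct with lithium N,N,N′-trimethylethylenediamide) | [Li]OC(N(C)CCN(C)C)c1ccc(OC)c(C)c1OC | intermediate (not isolated)
3 | ortho-lithiated α-amino alkoxide | [Li]OC(N(C)CCN(C)C)c1c([Li])cc(OC)c(C)c1OC | intermediate (not isolated)
4 | ortho-chlorinated α-amino alkoxide | [Li]OC(N(C)CCN(C)C)c1c(Cl)cc(OC)c(C)c1OC | intermediate (not isolated)
5 | 6-chloro-2,4-dimethoxy-3-methylbenzaldehyde | O=Cc1c(Cl)cc(OC)c(C)c1OC | intermediate
6 | 1-chloro-2-methylpropan-2-ol | CC(C)(O)CCl | starting material
7 | 3-phenylpropanal | O=CCCc1ccccc1 | starting material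
8 | lithium 1-lithio-2-methylpropan-2-olate (β-oxido alkyllithium) | [Li]CC(C)(C)O[Li] | intermediate (not isolated)
9 | dilithium 1-(6-chloro-2,4-dimethoxy-3-methylphenyl)-3-methylbutane-1,3-diolate (racemic) | [Li]OC(CC(C)(C)O[Li])c1c(Cl)cc(OC)c(C)c1OC | intermediate (not isolated)
10 | ring-lithiated chloroarene (lithium between Cl and OMe) | [Li]OC(CC(C)(C)O[Li])c1c(Cl)c([Li])c(OC)c(C)c1OC | intermediate (not isolated)
11 | aryne (triple bond across the future C8–C8a) | [Li]OC(CC(C)(C)O[Li])C1=C(OC)C(C)=C(OC)C#C1 | intermediate (not isolated)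
12 | lithium 8-lithio-5,7-dimethoxy-2,2,6-trimethylchroman-4-olate (racemic) | [Li]OC1CC(C)(C)Oc2c([Li])c(OC)c(C)c(OC)c12 | intermediate (not isolated)
13 | 1-(4-hydroxy-5,7-dimethoxy-2,2,6-trimethylchroman-8-yl)-3-phenylpropan-1-ol (racemic, mixture of diastereomers) | Cc1c(OC)c(C(O)CCc2ccccc2)c2c(c1OC)C(O)CC(C)(C)O2 | intermediate
14 | 5,7-dimethoxy-2,2,6-trimethyl-8-(3-phenylpropanoyl)chroman-4-one | Cc1c(OC)c(C(=O)CCc2ccccc2)c2c(c1OC)C(=O)CC(C)(C)O2 | intermediate
15 | 5,7-dihydroxy-2,2,6-trimethyl-8-(3-phenylpropanoyl)chroman-4-one | Cc1c(O)c(C(=O)CCc2ccccc2)c2c(c1O)C(=O)CC(C)(C)O2 | intermediate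
16 | 5,7-bis(allyloxy)-2,2,6-trimethyl-8-(3-phenylpropanoyl)chroman-4-one | Cc1c(OCC=C)c(C(=O)CCc2ccccc2)c2c(c1OCC=C)C(=O)CC(C)(C)O2 | intermediate
17 | 1-[(4R)-5,7-bis(allyloxy)-4-hydroxy-2,2,6-trimethylchroman-8-yl]-3-phenylpropan-1-one | Cc1c(OCC=C)c(C(=O)CCc2ccccc2)c2c(c1OCC=C)[C@H](O)CC(C)(C)O2 | intermediate
18 | 1-[(4R)-4,5,7-trihydroxy-2,2,6-trimethylchroman-8-yl]-3-phenylpropan-1-one (2′,4′,4″-trihydroxy-3′,6″,6″-trimethylpyrano[2″,3″:6′,5′]dihydrochalcone) | Cc1c(O)c(C(=O)CCc2ccccc2)c2c(c1O)[C@H](O)CC(C)(C)O2 | target

**Summary and risk assessment**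

Total step count: 7. Longest linear sequence: 7 steps (1 → 5 → 13 → 14 → 15 → 16 → 17 → 18); reagent 8 is generated in the flask from 6 within step 2.

Steps most likely to fail:

1. Step 2 (proposed new method). The aryne may be consumed intermolecularly (addition of a second aryllithium or alkoxide, giving biaryls and oligomers) before the tethered alkoxide closes ring B. A slight excess of LiC10H8 may reduce the aldehyde or the C–Cl bond, and the hindered aryllithium may deprotonate aldehyde 7 instead of adding to it. The fallback uses known chemistry and sets out from 5. Addition of 8 at −78 °C with a cold aqueous quench should give 1-(6-chloro-2,4-dimethoxy-3-methylphenyl)-3-methylbutane-1,3-diol F1. Palladium-catalysed intramolecular C–O cross-coupling of the aryl chloride with the tertiary alcohol (Pd(OAc)2, 2-(di-tert-butylphosphino)-1,1′-binaphthyl, Cs2CO3, toluene, 80 °C) should then close ring B to 5,7-dimethoxy-2,2,6-trimethylchroman-4-ol F2. Finally n-BuLi (2.2 equiv, THF, 0 °C) should lithiate C8 between O1 and the 7-methoxy group (directed ortho-metalation, giving the same species as 12), and addition to 7 comes back to the route at 13.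

2. Step 6. Hydride transfer to the electron-rich, peri-substituted C4 carbonyl may be slow, leading to incomplete conversion or eroded enantioselectivity, and some reduction of the side-chain ketone may compete. The fallback replaces asymmetric catalysis by resolution and sets out from 16. NaBH4 (MeOH/THF, −20 °C) should reduce only the ring ketone to racemic 1-[5,7-bis(allyloxy)-4-hydroxy-2,2,6-trimethylchroman-8-yl]-3-phenylpropan-1-one F3. Lipase-catalysed kinetic resolution (immobilised Candida antarctica lipase B, vinyl acetate, tert-butyl methyl ether, 40 °C) should acylate the (R)-enantiomer to (4R)-5,7-bis(allyloxy)-2,2,6-trimethyl-8-(3-phenylpropanoyl)chroman-4-yl acetate F4 and leave 1-[(4S)-5,7-bis(allyloxy)-4-hydroxy-2,2,6-trimethylchroman-8-yl]-3-phenylpropan-1-one F5, which is recycled to 16 by Dess–Martin oxidation. Methanolysis of F4 (K2CO3, MeOH, 0 °C) comes back to the route at 17.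

3. Step 7. The liberated electron-rich phenoxide may recapture the π-allyl palladium cation at a ring carbon (dearomatising C-allylation), or the hindered ethers may cleave incompletely. The fallback changes the protecting group and sets out from 15. Silylation (TBSOTf, 2,6-lutidine, CH2Cl2, 0 °C) should give 5,7-bis(tert-butyldimethylsilyloxy)-2,2,6-trimethyl-8-(3-phenylpropanoyl)chroman-4-one F6. The transfer hydrogenation of step 6 should give 1-[(4R)-5,7-bis(tert-butyldimethylsilyloxy)-4-hydroxy-2,2,6-trimethylchroman-8-yl]-3-phenylpropan-1-one F7. Buffered fluoride (Bu4NF/AcOH, THF, 0 °C) then comes back to the route at 18.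

Further compounds
F1 | step 2 | 1-(6-chloro-2,4-dimethoxy-3-methylphenyl)-3-methylbutane-1,3-diol (racemic) | CC(C)(O)CC(O)c1c(Cl)cc(OC)c(C)c1OC
F2 | step 2 | 5,7-dimethoxy-2,2,6-trimethylchroman-4-ol (racemic) | Cc1c(OC)cc2c(c1OC)C(O)CC(C)(C)O2
F3 | step 6 | 1-[5,7-bis(allyloxy)-4-hydroxy-2,2,6-trimethylchroman-8-yl]-3-phenylpropan-1-one (racemic) | Cc1c(OCC=C)c(C(=O)CCc2ccccc2)c2c(c1OCC=C)C(O)CC(C)(C)O2
F4 | step 6 | (4R)-5,7-bis(allyloxy)-2,2,6-trimethyl-8-(3-phenylpropanoyl)chroman-4-yl acetate | Cc1c(OCC=C)c(C(=O)CCc2ccccc2)c2c(c1OCC=C)[C@H](OC(C)=O)CC(C)(C)O2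
F5 | step 6 | 1-[(4S)-5,7-bis(allyloxy)-4-hydroxy-2,2,6-trimethylchroman-8-yl]-3-phenylpropan-1-one | Cc1c(OCC=C)c(C(=O)CCc2ccccc2)c2c(c1OCC=C)[C@@H](O)CC(C)(C)O2
F6 | step 7 | 5,7-bis(tert-butyldimethylsilyloxy)-2,2,6-trimethyl-8-(3-phenylpropanoyl)chroman-4-one | Cc1c(O[Si](C)(C)C(C)(C)C)c(C(=O)CCc2ccccc2)c2c(c1O[Si](C)(C)C(C)(C)C)C(=O)CC(C)(C)O2
F7 | step 7 | 1-[(4R)-5,7-bis(tert-butyldimethylsilyloxy)-4-hydroxy-2,2,6-trimethylchroman-8-yl]-3-phenylpropan-1-one | Cc1c(O[Si](C)(C)C(C)(C)C)c(C(=O)CCc2ccccc2)c2c(c1O[Si](C)(C)C(C)(C)C)[C@H](O)CC(C)(C)O2
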